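## The problem

Compound 18 is a single oxolane ring (O1, C2–C5) with three contiguous stereocentres. C2 (R) carries a 3,4,5-trimethoxyphenyl group, C3 (S) a hydroxymethyl group and C4 (S) a 3-hydroxy-4,5-dimethoxybenzyl group; aryl and CH2OH are trans, CH2OH and benzyl are cis, and C5 is a methylene. The two arenes differ only by OH against OMe at one position, so they must arrive in separate building blocks and the phenol must stay masked until the end. The 2,3-trans relationship is the relaxed one, but the 3,4-cis relationship is the strained one and has to be set kinetically, under control of the group already on C3. There is no obvious chiral-pool source, so absolute configuration is best introduced once, catalytically, at C2/C3, which then govern C4. The fragile spots are the C2–O1 bond (a benzylic ether that strong Lewis acid can ionise and palladium can hydrogenolyse), the free phenol and primary alcohol toward base and hydride, and any C3 ester next to the ring oxygen, whose enolate would expel O1 as in the ring-opening half of the Stobbe condensation. The enabling feature is the C2–C3 pair: a benzylic carbinol carbon bonded to a carbon with a one-carbon branch at the carboxyl oxidation level, with C4–C5 as an acetate arm on C3 whose end carbon is bonded to O1. Read backwards, 18 is a reduced 2-aryl paraconate, and that lactone is the reduced and cyclised form of a 2-aroylsuccinate whose α-carbon racemises freely, which is the precondition for a dynamic kinetic resolution.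

## Retrosynthesis

**Protecting groups (18 ⇒ 17).** The last operation cleaves the two O–Si bonds of the bis(triisopropylsilyl) ether 17. Silyl ethers are preferred to benzyl ethers because a final hydrogenolysis would endanger the benzylic C2–O1 bond, and to acetals because acid would do the same. The forward step only has to be mild, and fluoride is.

**C5 oxidation level (17 ⇒ 16 ⇒ 15).** The C5 methylene is traced through lactol 16 to the carbonyl of lactone 15; only two C5–H bonds are cut. Closing O1–C2 through a benzylic cation would give up the configuration at C2, and closing O1–C5 by displacement from a diol adds steps (it is kept as a fallback). The lactone keeps O1–C5 intact from the key step on and makes C4 enolisable for attaching the benzyl group. The forward reduction must remove the lactol hydroxyl without ionising C2–O1.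

**C4 configuration (15 ⇒ 14).** The C4–H and C7'–H bonds are cut to give the (E)-benzylidene lactone 14 (C7' is the benzylic carbon of the C4 side chain). Direct benzylation of the lactone enolate would place the benzyl group trans to the C3 branch, the wrong isomer. Adding hydrogen to the exocyclic alkene from the face opposite that branch puts it cis. The precursor has one stereocentre fewer; the forward step has to deliver hydrogen anti to the C3 group and spare the benzylic lactone.

**C4–C7' bond (14 ⇒ 12 ⇒ 9 + 11; 11 ⇒ 10).** The C4=C7' bond is cut by a retro-aldol condensation to lactone 9 and aldehyde 11, through aldol 12 and its mesylate 13. This is the convergent cut: it divides the molecule into its two aryl halves and uses the only acidic position of 9. Aldehyde 11 comes from commercial phenol 10 by O-silylation; a silyl group rather than benzyl lets the later hydrogenation be stopped at the alkene.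

**C3 branch (9 ⇒ 8 ⇒ 7 ⇒ 5).** The silyloxymethyl group of 9 is traced through alcohol 8 and acid 7 to the ethyl ester of paraconate 5. The adjustment is made before the aldol on purpose: a C3 ester would offer a second acidic site whose enolate ejects O1, whereas a silyloxymethyl group is neither acidic nor epimerisable and is bulkier for the hydrogenation. The forward steps need only the known preference of borane for an acid over a lactone.

**Key disconnection (5 ⇒ 4 ⇒ 3).** Lactone 5 is opened at the acyl bond O1–C5 to the hydroxy diester 4, and removal of the C2 hydride leads to the racemic keto diester 3. Against an aldol construction of C2–C3, which would need a stoichiometric controller, this cut sets both stereocentres in one catalytic operation from an achiral-at-equilibrium substrate. The forward reaction must select one ketone face and one enantiomer of a racemising substrate, then close a five-membered lactone.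

**C3–C4 bond (3 ⇒ 1 + 2).** Keto diester 3 is cut between C3 and C4 to the commercial β-keto ester 1 and ethyl bromoacetate 2. The forward step is an ordinary enolate alkylation; its lack of stereocontrol is harmless because the next step is dynamic.

## Roads not taken

**Alternative 1:** The two exocyclic carbons on C3 and C4 are removed together as a ketene unit, leaving the dihydrofuran A2. Forward, dichloroketene (from trichloroacetyl chloride and zinc) would add [2+2] across C3=C4 anti to the aryl group to give the cis-fused dichlorocyclobutanone A1.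
- Merit: ring fusion forces the C3 and C4 branches cis and the anti approach puts them trans to the aryl group. On this point it is stronger than the chosen plan, where 3,4-cis rests on a facial preference in a hydrogenation.
- Weak points: the alkene of A2 is unpolarised, so the orientation of the ketene rests on a modest steric bias. The four-membered ring must then be cleaved, the CCl2 carbon dechlorinated and joined to the phenol-bearing arene; during this C4 sits α to a carbonyl and can drift to 3,4-trans. A2 itself needs an enantioselective synthesis.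
- Comparison: the chosen plan sets against the geometric certainty of A1 a sequence in which every step is a known operation on this lactone class and no ring has to be built and destroyed.

**Alternative 2:** The C3–C4 bond is cut, giving the acyclic epoxy cinnamyl ether A4 in which O1 already links C2 and C5. Forward, Cp2TiCl (trivalent titanium, from Cp2TiCl2 and zinc) would open the epoxide to the C3 radical, which closes 5-exo onto the cinnamyl alkene; reduction and protonation of the benzylic radical would give A3, the O-benzyl ether of the target.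
- Merit: the ring, the C3–C4 bond and two stereocentres arise in one step and the hydroxymethyl group appears unprotected. In step economy this road is clearly better, perhaps half the length.
- Weak points: stereocontrol comes from a flexible radical transition state; 2,3-trans is dependable, but the 3,4 relationship usually forms as a mixture that must be separated. A4 must be made enantio-enriched, most plausibly by a kinetic resolution with a 50% ceiling. Debenzylation of A3 by hydrogenolysis would put the C2–O1 bond at risk, though another phenol group could cure that.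
- Comparison: the chosen plan is longer, but it takes its absolute configuration from a dynamic resolution that can convert all the material and sets C4 in a separate step with an established facial bias.

**Alternative 3:** The C2–C3 bond is cut, giving the α-diazo lactone A6 with a trimethoxybenzyl ether side chain. Forward, Rh2(OAc)4 (divalent rhodium) would form the carbenoid at C3, which inserts into a benzylic C–H bond of the ether to close the oxolane cis-fused to the lactone, giving A5.
- Merit: convergent, with a late C–C bond formation at an activated C–H bond; the cis fusion fixes 3,4-cis by geometry, which the chosen plan cannot claim.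
- Weak points: diazo transfer onto a lactone needs prior activation. The carbenoid can also add to the electron-rich arenes (Büchner reaction) or form an oxonium ylide at the ether oxygen. The C2 configuration depends on a transition-state preference. A5 must then be opened by hydrogenolysis of the lactone benzylic C–O bond in the presence of the equally benzylic C2–O1 bond. A6 needs its own asymmetric synthesis.
- Comparison: the chosen plan answers with ordinary reagents and no chemoselectivity problem of that severity.

Key step: step 2

Assumption: a ketoreductase that accepts 3 and gives the (2R,3R) series is taken to be found by screening a commercial NADPH-dependent panel; the route does not depend on one named enzyme.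

Remark on locants: O1 and C2–C5 in the discussion are the ring atoms of target 18 and keep these labels in every intermediate; systematic names of lactones number the ring from the carbonyl carbon.

## Route

**Step 1**
Reactants: 1 ethyl 3-oxo-3-(3,4,5-trimethoxyphenyl)propanoate; 2 ethyl bromoacetate
Product: 3 diethyl 2-(3,4,5-trimethoxybenzoyl)butanedioate (racemic)
Conditions: NaH (1.05 equiv), THF, 0 °C; then 2 (1.0 equiv), 0 °C → rt
Reagents that add atoms: none
Why: SN2 C-alkylation of the sodium enolate of a β-keto ester by an α-bromo ester forms the C3–C4 bond; one equivalent of halide limits dialkylation. The new centre forms racemic and stays labile, which step 2 exploits.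

**Step 2**
Reactants: 3 diethyl 2-(3,4,5-trimethoxybenzoyl)butanedioate
Product: 5 ethyl (2R,3R)-5-oxo-2-(3,4,5-trimethoxyphenyl)oxolane-3-carboxylate, via hydroxy diester 4 (not isolated)
Conditions: ketoreductase (NADPH-dependent, chosen by panel screening), NADP+ (cat.), D-glucose, glucose dehydrogenase, KH2PO4/K2HPO4 buffer pH 7.0, DMSO (10% v/v), 30 °C; toluene extraction, then TsOH·H2O (cat.), 50 °C
Reagents that add atoms: none
Why: Enzymatic dynamic reductive kinetic resolution followed by lactonisation. The C3–H of 3 lies between the aryl ketone and an ester, so the enantiomers of 3 interconvert through the enol in the neutral buffer faster than the disfavoured one is reduced. The ketoreductase binds one enantiomer and transfers hydride from NADPH to one face of its ketone, while glucose dehydrogenase oxidises glucose to return NADPH. C2 (R) is thus fixed by the face the active site presents to the cofactor and C3 (R) by the enantiomer the pocket accepts, so a single hydroxy diester 4 should accumulate. With catalytic TsOH the C2 hydroxyl attacks the ester carbonyl of the acetate arm and ethanol leaves, a 5-exo-trig acyl substitution that forms the O1–C5 bond and the oxolanone ring; attack on the C3 ester would need a four-membered ring. The closest known reaction type is the ketoreductase reduction of α-substituted aryl β-keto esters under dynamic kinetic resolution, and reduced 2-acylsuccinates are known to lactonise to paraconates. The step needs chemoselectivity for the ketone over two esters and one stereoisomer out of four; the substrate supplies the acidic α-hydrogen for racemisation and a clear shape difference between the flat aryl group and the branched succinate side for face discrimination. The 2,3-trans lactone is also the more stable C3 epimer, so ring closure does not endanger C3.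

**Step 3**
Reactants: 5 ethyl (2R,3R)-5-oxo-2-(3,4,5-trimethoxyphenyl)oxolane-3-carboxylate
Product: 7 (2R,3R)-5-oxo-2-(3,4,5-trimethoxyphenyl)oxolane-3-carboxylic acid, via ring-opened hydroxy diacid 6 (not isolated)
Conditions: LiOH·H2O (3 equiv), THF/H2O 3:1, 0 °C → rt; then 2 M HCl to pH 1, 40 °C
Reagents that add atoms: lithium hydroxide, [Li+].[OH-]; water, O
Why: Hydroxide saponifies the ethyl ester and opens the lactone by acyl–oxygen cleavage to the dicarboxylate 6; on acidification only the acetate-arm carboxyl can close again (five-membered against four-membered ring). No bond to C2 or C3 is broken, and hydroxide addition to the lactone carbonyl in water is much faster than deprotonation at C3, the event that would eject O1.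

**Step 4**
Reactants: 7 (2R,3R)-5-oxo-2-(3,4,5-trimethoxyphenyl)oxolane-3-carboxylic acid
Product: 8 (4S,5R)-4-(hydroxymethyl)-5-(3,4,5-trimethoxyphenyl)oxolan-2-one
Conditions: BH3·SMe2 (1.5 equiv), THF, 0 °C → rt; MeOH quench
Reagents that add atoms: none
Why: Borane reduces a carboxylic acid through its acyloxyborane far faster than it attacks a lactone, so only the C3 carboxyl becomes the primary alcohol; C3 is then no longer α to a carbonyl and is locked. The crude alcohol is silylated at once, since a free hydroxymethyl group beside the lactone could translactonise.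

**Step 5**
Reactants: 8 (4S,5R)-4-(hydroxymethyl)-5-(3,4,5-trimethoxyphenyl)oxolan-2-one
Product: 9 (4S,5R)-4-{[(triisopropylsilyl)oxy]methyl}-5-(3,4,5-trimethoxyphenyl)oxolan-2-one
Conditions: iPr3SiCl (1.2 equiv), imidazole (2.5 equiv), DMF, 0 °C → rt
Reagents that add atoms: triisopropylsilyl chloride, CC(C)[Si](Cl)(C(C)C)C(C)C
Why: Standard silylation of a primary alcohol with a silyl chloride and imidazole. The triisopropylsilyl ether withstands the amide base, hydride and Lewis acid of later steps and adds bulk on the C3 face for step 9.

**Step 6**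
Reactants: 10 3-hydroxy-4,5-dimethoxybenzaldehyde
Product: 11 3,4-dimethoxy-5-[(triisopropylsilyl)oxy]benzaldehyde
Conditions: iPr3SiCl (1.2 equiv), imidazole (2.5 equiv), DMF, rt
Reagents that add atoms: triisopropylsilyl chloride, CC(C)[Si](Cl)(C(C)C)C(C)C
Why: O-Silylation of the phenol under the same conditions. The aryl triisopropylsilyl ether tolerates lithium enolates and DBU better than smaller silyl ethers, is inert to hydrogenation and leaves with fluoride together with the alkyl silyl ether.

**Step 7**
Reactants: 9 (4S,5R)-4-{[(triisopropylsilyl)oxy]methyl}-5-(3,4,5-trimethoxyphenyl)oxolan-2-one; 11 3,4-dimethoxy-5-[(triisopropylsilyl)oxy]benzaldehyde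
Product: 12 (3S,4S,5R)-3-[{3,4-dimethoxy-5-[(triisopropylsilyl)oxy]phenyl}(hydroxy)methyl]-4-{[(triisopropylsilyl)oxy]methyl}-5-(3,4,5-trimethoxyphenyl)oxolan-2-one (mixture of carbinol epimers)
Conditions: LiN(SiMe3)2 (1.1 equiv), THF, −78 °C; then 11, −78 °C; sat. aq. NH4Cl
Reagents that add atoms: none
Why: Aldol addition of a γ-butyrolactone lithium enolate to a non-enolisable aryl aldehyde forms the C4–C7' bond; 9 has one acidic position and no leaving group β to the enolate. The configurations formed at C4 (expected trans to the C3 branch) and at the carbinol are erased in step 8.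

**Step 8**
Reactants: 12 (3S,4S,5R)-3-[{3,4-dimethoxy-5-[(triisopropylsilyl)oxy]phenyl}(hydroxy)methyl]-4-{[(triisopropylsilyl)oxy]methyl}-5-(3,4,5-trimethoxyphenyl)oxolan-2-one
Product: 14 (3E,4S,5R)-3-({3,4-dimethoxy-5-[(triisopropylsilyl)oxy]phenyl}methylidene)-4-{[(triisopropylsilyl)oxy]methyl}-5-(3,4,5-trimethoxyphenyl)oxolan-2-one, via mesylate 13 (not isolated)
Conditions: MsCl (1.5 equiv), Et3N (3 equiv), CH2Cl2, 0 °C; then DBU (2 equiv), 0 °C → rt
Reagents that add atoms: none
Why: Mesylation of the secondary alcohol and base-induced E1cB elimination through the lactone enolate give the conjugated (E)-benzylidene lactone, the isomer in which the aryl group avoids the lactone carbonyl. C3 is not acidic and keeps its configuration.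

**Step 9**
Reactants: 14 (3E,4S,5R)-3-({3,4-dimethoxy-5-[(triisopropylsilyl)oxy]phenyl}methylidene)-4-{[(triisopropylsilyl)oxy]methyl}-5-(3,4,5-trimethoxyphenyl)oxolan-2-one
Product: 15 (3S,4S,5R)-3-({3,4-dimethoxy-5-[(triisopropylsilyl)oxy]phenyl}methyl)-4-{[(triisopropylsilyl)oxy]methyl}-5-(3,4,5-trimethoxyphenyl)oxolan-2-one
Conditions: H2 (1 atm), 10% Pd/C, EtOAc, rt, stopped after 1 equiv H2
Reagents that add atoms: none
Why: Heterogeneous syn-hydrogenation of the exocyclic alkene: allylic strain with the (E)-aryl group turns the silyloxymethyl group on C3 out of the ring plane, so hydrogen arrives from the opposite face and the benzyl group ends cis to the C3 branch, setting C4 (S in the target). Addition anti to the β-substituent, even with a trans γ-substituent on that face, is the usual outcome for α-alkylidene butyrolactones of this pattern. Stopping after one equivalent of hydrogen spares the benzylic C2–O1 bond.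

**Step 10**
Reactants: 15 (3S,4S,5R)-3-({3,4-dimethoxy-5-[(triisopropylsilyl)oxy]phenyl}methyl)-4-{[(triisopropylsilyl)oxy]methyl}-5-(3,4,5-trimethoxyphenyl)oxolan-2-one
Product: 16 (3S,4S,5R)-3-({3,4-dimethoxy-5-[(triisopropylsilyl)oxy]phenyl}methyl)-4-{[(triisopropylsilyl)oxy]methyl}-5-(3,4,5-trimethoxyphenyl)oxolan-2-ol (mixture of anomers)
Conditions: iBu2AlH (1.2 equiv), CH2Cl2, −78 °C
Reagents that add atoms: none
Why: Partial reduction of a lactone to the lactol: at −78 °C the aluminium hemiacetal persists until work-up, and silyl ethers are inert. The lactol is used crude so that C4, now α to a masked aldehyde, has no chance to epimerise.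

**Step 11**
Reactants: 16 (3S,4S,5R)-3-({3,4-dimethoxy-5-[(triisopropylsilyl)oxy]phenyl}methyl)-4-{[(triisopropylsilyl)oxy]methyl}-5-(3,4,5-trimethoxyphenyl)oxolan-2-ol
Product: 17 (2R,3S,4S)-4-({3,4-dimethoxy-5-[(triisopropylsilyl)oxy]phenyl}methyl)-3-{[(triisopropylsilyl)oxy]methyl}-2-(3,4,5-trimethoxyphenyl)oxolane
Conditions: Et3SiH (3 equiv), BF3·OEt2 (1.5 equiv), CH2Cl2, −78 → −40 °C
Reagents that add atoms: none
Why: Ionic deoxygenation of a lactol: BF3·OEt2 removes the anomeric hydroxyl to give the cyclic oxocarbenium ion at C5, which Et3SiH reduces to the methylene; no stereocentre is formed. At low temperature the lactol ionises far more readily than the benzylic C2–O1 ether, whose aryl group is a weaker cation stabiliser than a para-alkoxyphenyl because its 4-methoxy group is twisted out of conjugation.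

**Step 12**
Reactants: 17 (2R,3S,4S)-4-({3,4-dimethoxy-5-[(triisopropylsilyl)oxy]phenyl}methyl)-3-{[(triisopropylsilyl)oxy]methyl}-2-(3,4,5-trimethoxyphenyl)oxolane
Product: 18 [(2R,3S,4S)-4-[(3-hydroxy-4,5-dimethoxyphenyl)methyl]-2-(3,4,5-trimethoxyphenyl)oxolan-3-yl]methanol (CNP0121704.1)
Conditions: Bu4NF (2.5 equiv), THF, 0 °C → rt; aq. NH4Cl
Reagents that add atoms: none
Why: Fluoride cleaves both Si–O bonds under conditions that leave the benzylic ether, the methyl ethers and all three stereocentres untouched, releasing the phenol and the primary alcohol of 18.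

## Compound list

1 | ethyl 3-oxo-3-(3,4,5-trimethoxyphenyl)propanoate | CCOC(=O)CC(=O)c1cc(OC)c(OC)c(OC)c1 | starting material
2 | ethyl bromoacetate | CCOC(=O)CBr | starting material
3 | diethyl 2-(3,4,5-trimethoxybenzoyl)butanedioate (racemic) | CCOC(=O)CC(C(=O)OCC)C(=O)c1cc(OC)c(OC)c(OC)c1 | intermediate
4 | diethyl (2R)-2-[(R)-hydroxy(3,4,5-trimethoxyphenyl)methyl]butanedioate (not isolated) | O[C@@H](c1cc(OC)c(OC)c(OC)c1)[C@H](C(=O)OCC)CC(=O)OCC | intermediate
5 | ethyl (2R,3R)-5-oxo-2-(3,4,5-trimethoxyphenyl)oxolane-3-carboxylate | O=C1O[C@@H](c2cc(OC)c(OC)c(OC)c2)[C@H](C(=O)OCC)C1 | intermediate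
6 | (2R)-2-[(R)-hydroxy(3,4,5-trimethoxyphenyl)methyl]butanedioic acid (formed as its dilithium salt, not isolated) | O[C@@H](c1cc(OC)c(OC)c(OC)c1)[C@H](C(=O)O)CC(=O)O | intermediate
7 | (2R,3R)-5-oxo-2-(3,4,5-trimethoxyphenyl)oxolane-3-carboxylic acid | O=C1O[C@@H](c2cc(OC)c(OC)c(OC)c2)[C@H](C(=O)O)C1 | intermediate
8 | (4S,5R)-4-(hydroxymethyl)-5-(3,4,5-trimethoxyphenyl)oxolan-2-one | O=C1O[C@@H](c2cc(OC)c(OC)c(OC)c2)[C@H](CO)C1 | intermediate
9 | (4S,5R)-4-{[(triisopropylsilyl)oxy]methyl}-5-(3,4,5-trimethoxyphenyl)oxolan-2-one | O=C1O[C@@H](c2cc(OC)c(OC)c(OC)c2)[C@H](CO[Si](C(C)C)(C(C)C)C(C)C)C1 | intermediate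
10 | 3-hydroxy-4,5-dimethoxybenzaldehyde | COc1cc(C=O)cc(O)c1OC | starting material
11 | 3,4-dimethoxy-5-[(triisopropylsilyl)oxy]benzaldehyde | COc1cc(C=O)cc(O[Si](C(C)C)(C(C)C)C(C)C)c1OC | intermediate
12 | (3S,4S,5R)-3-[{3,4-dimethoxy-5-[(triisopropylsilyl)oxy]phenyl}(hydroxy)methyl]-4-{[(triisopropylsilyl)oxy]methyl}-5-(3,4,5-trimethoxyphenyl)oxolan-2-one (carbinol epimers) | O=C1O[C@@H](c2cc(OC)c(OC)c(OC)c2)[C@H](CO[Si](C(C)C)(C(C)C)C(C)C)[C@H]1C(O)c3cc(OC)c(OC)c(O[Si](C(C)C)(C(C)C)C(C)C)c3 | intermediate
13 | methanesulfonate of 12 at the carbinol oxygen (not isolated) | O=C1O[C@@H](c2cc(OC)c(OC)c(OC)c2)[C@H](CO[Si](C(C)C)(C(C)C)C(C)C)[C@H]1C(OS(C)(=O)=O)c3cc(OC)c(OC)c(O[Si](C(C)C)(C(C)C)C(C)C)c3 | intermediate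
14 | (3E,4S,5R)-3-({3,4-dimethoxy-5-[(triisopropylsilyl)oxy]phenyl}methylidene)-4-{[(triisopropylsilyl)oxy]methyl}-5-(3,4,5-trimethoxyphenyl)oxolan-2-one | O=C1O[C@@H](c2cc(OC)c(OC)c(OC)c2)[C@H](CO[Si](C(C)C)(C(C)C)C(C)C)/C1=C\c3cc(OC)c(OC)c(O[Si](C(C)C)(C(C)C)C(C)C)c3 | intermediate
15 | (3S,4S,5R)-3-({3,4-dimethoxy-5-[(triisopropylsilyl)oxy]phenyl}methyl)-4-{[(triisopropylsilyl)oxy]methyl}-5-(3,4,5-trimethoxyphenyl)oxolan-2-one | O=C1O[C@@H](c2cc(OC)c(OC)c(OC)c2)[C@H](CO[Si](C(C)C)(C(C)C)C(C)C)[C@@H]1Cc3cc(OC)c(OC)c(O[Si](C(C)C)(C(C)C)C(C)C)c3 | intermediate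
16 | (3S,4S,5R)-3-({3,4-dimethoxy-5-[(triisopropylsilyl)oxy]phenyl}methyl)-4-{[(triisopropylsilyl)oxy]methyl}-5-(3,4,5-trimethoxyphenyl)oxolan-2-ol (anomers) | OC1O[C@@H](c2cc(OC)c(OC)c(OC)c2)[C@H](CO[Si](C(C)C)(C(C)C)C(C)C)[C@@H]1Cc3cc(OC)c(OC)c(O[Si](C(C)C)(C(C)C)C(C)C)c3 | intermediate
17 | (2R,3S,4S)-4-({3,4-dimethoxy-5-[(triisopropylsilyl)oxy]phenyl}methyl)-3-{[(triisopropylsilyl)oxy]methyl}-2-(3,4,5-trimethoxyphenyl)oxolane | C1O[C@@H](c2cc(OC)c(OC)c(OC)c2)[C@H](CO[Si](C(C)C)(C(C)C)C(C)C)[C@@H]1Cc3cc(OC)c(OC)c(O[Si](C(C)C)(C(C)C)C(C)C)c3 | intermediate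
18 | [(2R,3S,4S)-4-[(3-hydroxy-4,5-dimethoxyphenyl)methyl]-2-(3,4,5-trimethoxyphenyl)oxolan-3-yl]methanol | COc1cc(C[C@@H]2CO[C@@H](c3cc(OC)c(OC)c(OC)c3)[C@@H]2CO)cc(O)c1OC | target

## Step count and least certain steps

Total: 12 steps. Longest linear sequence: 11 steps (steps 1–5 and 7–12, from 1 to 18); step 6 is a one-step side branch.

**Step 2 (key step).** The likeliest failure is incomplete dynamic resolution: reduction of the mismatched enantiomer competing with racemisation, or an enzyme that accepts the bulky aroylsuccinate only slowly or sets the opposite configuration at C3. The fallback replaces the enzyme by a chemocatalytic dynamic resolution. It sets out from 3, which is reduced by asymmetric transfer hydrogenation with RuCl(p-cymene)[(R,R)-TsDPEN] in HCO2H/Et3N; the amine keeps the α-centre racemising and the ligand enantiomer is chosen by analogy with simple aryl ketones. The resulting 4 is lactonised as before, and the route is rejoined at 5. This fallback makes no compound outside the list (entry F0).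

**Step 9.** Two processes threaten it: delivery of hydrogen from the face of the C3 branch (giving the 3,4-trans lactone), and hydrogenolysis of the benzylic C2–O1 bond on prolonged contact with palladium. The fallback avoids hydrogenation and sets C4 by enolate protonation. Aldehyde 11 is reduced with NaBH4 in MeOH to {3,4-dimethoxy-5-[(triisopropylsilyl)oxy]phenyl}methanol F1, which CBr4/PPh3 (Appel reaction) converts to [5-(bromomethyl)-2,3-dimethoxyphenoxy]triisopropylsilane F2. The lithium enolate of 9 (LiN(SiMe3)2, THF, −78 °C) is alkylated with F2 anti to the C3 branch to give the 3,4-trans lactone (3R,4S,5R)-3-({3,4-dimethoxy-5-[(triisopropylsilyl)oxy]phenyl}methyl)-4-{[(triisopropylsilyl)oxy]methyl}-5-(3,4,5-trimethoxyphenyl)oxolan-2-one F3. Re-enolisation of F3 and quenching at −78 °C with a hindered proton donor (2,6-di-tert-butylphenol) protonates C4 from the face opposite the C3 branch. This sequence sets out from 9 and rejoins the route at 15.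

**Step 11.** The risk is ionisation of the benzylic C2–O1 bond by BF3·OEt2 (epimerisation at C2 or ring opening), or partial loss of a silyl group. The fallback closes the ether by displacement instead of reduction. From 15, LiBH4 in THF opens the lactone to (1R,2S,3S)-3-({3,4-dimethoxy-5-[(triisopropylsilyl)oxy]phenyl}methyl)-2-{[(triisopropylsilyl)oxy]methyl}-1-(3,4,5-trimethoxyphenyl)butane-1,4-diol F4. The primary hydroxyl is sulfonylated selectively (MsCl 1.05 equiv, Et3N, CH2Cl2, −20 °C) to (2S,3S,4R)-2-({3,4-dimethoxy-5-[(triisopropylsilyl)oxy]phenyl}methyl)-4-hydroxy-3-{[(triisopropylsilyl)oxy]methyl}-4-(3,4,5-trimethoxyphenyl)butyl methanesulfonate F5. KOC(CH3)3 in THF at 0 °C then drives an intramolecular Williamson etherification (5-exo-tet) in which the C2–O bond is never broken. The route is rejoined at 17.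

**Step 8.** Under DBU the exocyclic double bond may migrate into the ring, which would destroy C3, or 12 may undergo retro-aldol cleavage during activation. The fallback builds the alkene by olefination. From 9, LiN(iPr)2 and ClP(O)(OEt)2 followed by a second portion of LiN(iPr)2 (oxygen-to-carbon phosphorus shift of the enol phosphate) give diethyl [(4S,5R)-2-oxo-4-{[(triisopropylsilyl)oxy]methyl}-5-(3,4,5-trimethoxyphenyl)oxolan-3-yl]phosphonate F6. Horner–Wadsworth–Emmons reaction of F6 with 11 (NaH, THF, 0 °C → rt) rejoins the route at 14 without a β-hydroxy lactone or a strong amidine base.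

## Further compounds

F0 | step 2 | none | none
F1 | step 9 | {3,4-dimethoxy-5-[(triisopropylsilyl)oxy]phenyl}methanol | COc1cc(CO)cc(O[Si](C(C)C)(C(C)C)C(C)C)c1OC
F2 | step 9 | [5-(bromomethyl)-2,3-dimethoxyphenoxy]triisopropylsilane | COc1cc(CBr)cc(O[Si](C(C)C)(C(C)C)C(C)C)c1OC
F3 | step 9 | (3R,4S,5R)-3-({3,4-dimethoxy-5-[(triisopropylsilyl)oxy]phenyl}methyl)-4-{[(triisopropylsilyl)oxy]methyl}-5-(3,4,5-trimethoxyphenyl)oxolan-2-one | O=C1O[C@@H](c2cc(OC)c(OC)c(OC)c2)[C@H](CO[Si](C(C)C)(C(C)C)C(C)C)[C@H]1Cc3cc(OC)c(OC)c(O[Si](C(C)C)(C(C)C)C(C)C)c3
F4 | step 11 | (1R,2S,3S)-3-({3,4-dimethoxy-5-[(triisopropylsilyl)oxy]phenyl}methyl)-2-{[(triisopropylsilyl)oxy]methyl}-1-(3,4,5-trimethoxyphenyl)butane-1,4-diol | OC[C@@H](Cc1cc(OC)c(OC)c(O[Si](C(C)C)(C(C)C)C(C)C)c1)[C@@H](CO[Si](C(C)C)(C(C)C)C(C)C)[C@@H](O)c1cc(OC)c(OC)c(OC)c1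
F5 | step 11 | (2S,3S,4R)-2-({3,4-dimethoxy-5-[(triisopropylsilyl)oxy]phenyl}methyl)-4-hydroxy-3-{[(triisopropylsilyl)oxy]methyl}-4-(3,4,5-trimethoxyphenyl)butyl methanesulfonate | CS(=O)(=O)OC[C@@H](Cc1cc(OC)c(OC)c(O[Si](C(C)C)(C(C)C)C(C)C)c1)[C@@H](CO[Si](C(C)C)(C(C)C)C(C)C)[C@@H](O)c1cc(OC)c(OC)c(OC)c1
F6 | step 8 | diethyl [(4S,5R)-2-oxo-4-{[(triisopropylsilyl)oxy]methyl}-5-(3,4,5-trimethoxyphenyl)oxolan-3-yl]phosphonate (epimers at C3) | O=C1O[C@@H](c2cc(OC)c(OC)c(OC)c2)[C@H](CO[Si](C(C)C)(C(C)C)C(C)C)C1P(=O)(OCC)OCC
A1 | alternative 1 | 7,7-dichloro-4-(3,4,5-trimethoxyphenyl)-3-oxabicyclo[3.2.0]heptan-6-one (cis-fused, aryl exo) | ClC1(Cl)[C@@H]2CO[C@@H](c3cc(OC)c(OC)c(OC)c3)[C@@H]2C1=O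
A2 | alternative 1 | (2R)-2-(3,4,5-trimethoxyphenyl)-2,5-dihydrofuran | C1O[C@@H](c2cc(OC)c(OC)c(OC)c2)C=C1
A3 | alternative 2 | [(2R,3S,4S)-4-{[3-(benzyloxy)-4,5-dimethoxyphenyl]methyl}-2-(3,4,5-trimethoxyphenyl)oxolan-3-yl]methanol | COc1cc(C[C@@H]2CO[C@@H](c3cc(OC)c(OC)c(OC)c3)[C@@H]2CO)cc(OCc2ccccc2)c1OC
A4 | alternative 2 | 2-[(S)-{[(2E)-3-[3-(benzyloxy)-4,5-dimethoxyphenyl]prop-2-en-1-yl]oxy}(3,4,5-trimethoxyphenyl)methyl]oxirane | COc1cc(/C=C/CO[C@@H](c2cc(OC)c(OC)c(OC)c2)C3CO3)cc(OCc4ccccc4)c1OC
A5 | alternative 3 | cis-fused 3-[3-(benzyloxy)-4,5-dimethoxyphenyl]-6-(3,4,5-trimethoxyphenyl)tetrahydro-1H,3H-furo[3,4-c]furan-1-one | COc1cc([C@H]3[C@@H]2CO[C@@H](c4cc(OC)c(OC)c(OC)c4)[C@@H]2C(=O)O3)cc(OCc2ccccc2)c1OC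
A6 | alternative 3 | 4,5-trans-5-[3-(benzyloxy)-4,5-dimethoxyphenyl]-3-diazo-4-{[(3,4,5-trimethoxyphenyl)methoxy]methyl}oxolan-2-one | COc1cc([C@H]3[C@H](COCc2cc(OC)c(OC)c(OC)c2)C(=[N+]=[N-])C(=O)O3)cc(OCc2ccccc2)c1OC
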